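The five-membered ring is closed last, at the C3–C4 bond. C4 is a fully substituted carbinol carbon lying between C3 and C5, so it can be carried as a secondary isopropyl carbinol on C5 of a complete seven-membered ring. A rhodium carbenoid at C3, generated from a diazoketone on the quaternary C1, inserts into the C4–H bond: one operation closes the five-membered ring, forms C3–C4 and makes C4 fully substituted with retention. The precursor is the cycloheptane with both tiglates (C6, C10), the C8–C9 epoxide, the diazoacetyl group on C1 and, cis to it on C5, the triethylsilyl-protected carbinol.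

Key step: step 17

Remark: the carbons are numbered C1 (ring fusion, methyl), C2 (carbinol), C3, C4 (isopropyl carbinol), C5 (ring fusion, H), C6 (tiglate), C7, C8 (methyl), C9 and C10 (tiglate), with the epoxide on C8–C9, and this numbering is kept for every intermediate; compounds 1, 3, 6, 12 and 19 are taken as commercial.

Step 1
Reactants: 1 methyl 4-methyl-3-oxopentanoate
Product: 2 methyl (3S)-3-hydroxy-4-methylpentanoate
Conditions: H2 (50 atm), RuCl2[(R)-BINAP] (0.1 mol%), MeOH, 50 °C
Reagents that add atoms: none
Why: Noyori asymmetric hydrogenation of a β-keto ester, in which the (R)-BINAP ruthenium catalyst should deliver hydrogen to the chelated ketone face that gives the C4 carbinol in the required configuration (descriptor S here because isopropyl outranks the ester methylene).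

Step 2
Reactants: 2 methyl (3S)-3-hydroxy-4-methylpentanoate; 3 tert-butyl bromoacetate
Product: 4 hydroxy diester
Conditions: LiN(i-Pr)2 (2.2 equiv), THF, −78 → −20 °C; then 3, DMPU, −78 → −20 °C
Reagents that add atoms: none
Why: Fráter–Seebach alkylation, in which the chelated lithium alkoxide–enolate dianion should be alkylated on the face away from the isopropyl group, setting C5 anti to the C4 hydroxyl.

Step 3
Reactants: 4 hydroxy diester
Product: 5 hydroxy Weinreb amide
Conditions: MeNH(OMe)·HCl, i-PrMgCl, THF, −20 → 0 °C
Reagents that add atoms: N,O-dimethylhydroxylamine hydrochloride, CNOC.Cl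
Why: Weinreb amide formation with the magnesium amide, which should attack the methyl ester and leave the hindered tert-butyl ester, while the C4 magnesium alkoxide protects C5 from epimerisation.

Step 4
Reactants: 5 hydroxy Weinreb amide; 6 2-methylallylmagnesium chloride
Product: 7 β-hydroxy ketone
Conditions: 6 (3 equiv), THF, −78 °C; cold aq. NH4Cl
Reagents that add atoms: none
Why: Grignard addition to a Weinreb amide stops at the chelated tetrahedral adduct, so the β,γ-unsaturated ketone (C6, C7, C8) should be released only on cold quench, without double addition or migration of the alkene into conjugation.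

Step 5
Reactants: 7 β-hydroxy ketone
Product: 8 syn-1,3-diol
Conditions: Et2BOMe, NaBH4, THF/MeOH (4:1), −78 °C; AcOH, then MeOH evaporation
Reagents that add atoms: none
Why: Narasaka–Prasad reduction, in which the diethylboron chelate holds the isopropyl group and the C5 substituent equatorial and external hydride adds axially, which should give the 1,3-syn diol and so set C6 anti to the C1 arm.

Step 6
Reactants: 8 syn-1,3-diol
Product: 9 hydroxy lactone
Conditions: KOt-Bu (0.2 equiv), THF, 0 °C → rt
Reagents that add atoms: none
Why: Base-catalysed lactonisation under equilibrating conditions, in which the γ-lactone closed through the less hindered C6 oxygen (unbranched methallyl rather than isopropyl on the ring next to the C5 substituent) should predominate over its regioisomer and leave the C4 hydroxyl free.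

Step 7
Reactants: 9 hydroxy lactone
Product: 10 silyl ether lactone
Conditions: TESOTf, 2,6-lutidine, CH2Cl2, −78 °C
Reagents that add atoms: triethylsilyl trifluoromethanesulfonate, CC[Si](CC)(CC)OS(=O)(=O)C(F)(F)F
Why: Silylation of the remaining secondary alcohol with a silyl triflate; triethylsilyl is chosen over a bulkier silyl group because the ether must later be cleaved from a fully substituted carbon under mild buffered conditions.

Step 8
Reactants: 10 silyl ether lactone
Product: 11 α-methyl lactone
Conditions: LiN(i-Pr)2, THF, −78 °C; MeI, −78 → −40 °C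
Reagents that add atoms: iodomethane, CI
Why: Lactone enolate alkylation, in which the methyl group should enter trans to the C5 substituent, although the configuration created at C1 is not important because this centre is enolised again in step 9.

Step 9
Reactants: 11 α-methyl lactone; 12 acrolein
Product: 13 aldol adducts (C10 epimers)
Conditions: LiN(i-Pr)2, THF, −78 → −40 °C; 12, −78 °C; aq. NH4Cl at −78 °C
Reagents that add atoms: none
Why: Aldol addition of the tetrasubstituted lactone enolate to acrolein on the ring face opposite to the C5 and C6 substituents should set the quaternary C1, while the new carbinol carbon C10 forms as an epimer mixture that converges in step 10.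

Step 10
Reactants: 13 aldol adducts (C10 epimers)
Product: 14 vinyl ketone
Conditions: Dess–Martin periodinane, NaHCO3, CH2Cl2, 0 °C → rt
Reagents that add atoms: none
Why: Dess–Martin oxidation of both allylic alcohols under buffered neutral conditions should give one non-enolisable vinyl ketone.

Step 11
Reactants: 14 vinyl ketone
Product: 15 allylic alcohol
Conditions: (R)-2-methyl-CBS-oxazaborolidine (0.3 equiv), catecholborane, toluene, −78 °C
Reagents that add atoms: none
Why: Corey–Bakshi–Shibata reduction, in which the oxazaborolidine should bind the ketone with the fully substituted C1 as the large group and vinyl as the small one and deliver hydride 1,2 to give the C10 carbinol (descriptor S at this stage).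

Step 12
Reactants: 15 allylic alcohol
Product: 16 open-chain methyl ketone diol
Conditions: MeLi (2.5 equiv), THF, −78 °C; AcOH/THF at −78 °C
Reagents that add atoms: methyllithium, [Li]C
Why: Addition of methyllithium to the hindered lactone should stop at the lithium hemiketal, which on cold protonation gives the methyl ketone (C2, C3) and frees the C6 hydroxyl.

Step 13
Reactants: 16 open-chain methyl ketone diol
Product: 17 cycloheptene diol
Conditions: second-generation Grubbs catalyst RuCl2(=CHPh)(H2IMes)(PCy3) (5 mol%), CH2Cl2 (2 mM), 40 °C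
Reagents that add atoms: none
Why: Ring-closing metathesis between the C10 vinyl and the C6 methallyl group should form the seven-membered ring with the trisubstituted C8–C9 alkene, the open hydroxy ketone being the form that cyclises and being fed by equilibration from its hemiketal.

Step 14
Reactants: 17 cycloheptene diol
Product: 18 epoxy diol
Conditions: VO(acac)2 (5 mol%), t-BuOOH, CH2Cl2, 0 °C → rt
Reagents that add atoms: tert-butyl hydroperoxide, CC(C)(C)OO
Why: Hydroxyl-directed epoxidation, in which the vanadium alkoxide of the allylic C10 hydroxyl should deliver oxygen to its own face of C8–C9, allylic delivery being much faster than delivery from the homoallylic C6 hydroxyl on the other face.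

Step 15
Reactants: 18 epoxy diol; 19 tigloyl chloride
Product: 20 bis-tiglate methyl ketone
Conditions: 19 (4 equiv), Et3N, DMAP, CH2Cl2, 0 → 40 °C
Reagents that add atoms: none
Why: DMAP-catalysed acylation of both secondary alcohols with the acid chloride; tiglate is the stable alkene geometry, so no isomerisation is expected.

Step 16
Reactants: 20 bis-tiglate methyl ketone
Product: 22 diazoketone, via trifluoroacetyl diketone 21 (not isolated)
Conditions: LiN(SiMe3)2 (1.1 equiv), THF, −78 °C; CF3CO2CH2CF3; aq. NH4Cl; then MsN3, Et3N, H2O, MeCN, rt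
Reagents that add atoms: 2,2,2-trifluoroethyl trifluoroacetate, O=C(OCC(F)(F)F)C(F)(F)F; methanesulfonyl azide, CS(=O)(=O)N=[N+]=[N-]
Why: Regitz diazo transfer in its detrifluoroacetylative variant: the methyl group is the only enolisable position of the ketone, its lithium enolate should be trifluoroacetylated at −78 °C before it can attack a tiglate, and the activated diketone then accepts the diazo group with loss of the trifluoroacetyl group.

Step 17
Reactants: 22 diazoketone
Product: 23 silyl-protected cyclopentanone
Conditions: Rh2(OAc)4 (2 mol%), CH2Cl2, rt, slow addition of 22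
Reagents that add atoms: none
Why: Dirhodium tetraacetate should convert the diazoketone into an electrophilic carbenoid at C3, which inserts into the C4–H bond through a three-centre transition state with hydride-transfer character. The closest known reaction is the rhodium-catalysed intramolecular 1,5 C–H insertion of α-diazoketones next to an ether oxygen, which gives cyclopentanones. The five-membered ring C1–C2–C3–C4–C5 closes by this 1,5 insertion onto a side chain that is cis to the diazoacetyl group, so the cis ring fusion is already fixed by C1 and C5. C4 becomes fully substituted with retention, because the C3–C4 bond forms on the face from which hydrogen leaves, so its configuration is the one set in step 1. Three C–H bonds stand in 1,5 position (C4–H, C6–H and the epoxide C9–H): C4–H is a methine activated by the silyl ether oxygen, C6–H is deactivated by its tiglate and C9–H by the high s character of the epoxide carbon, while C10–H and the C1 methyl would give four-membered rings. Ester and epoxide oxygens and the hindered silyl ether are poor ylide formers, and the electron-poor tiglate alkenes resist cyclopropanation.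

Step 18
Reactants: 23 silyl-protected cyclopentanone
Product: 24 β-hydroxy ketone
Conditions: HF·pyridine, pyridine, THF, 0 °C
Reagents that add atoms: none
Why: Fluoride cleavage of the tertiary triethylsilyl ether under pyridine-buffered, non-basic conditions should avoid retro-aldol opening or β-elimination of the β-hydroxy ketone, acyl migration and opening of the epoxide.

Step 19
Reactants: 24 β-hydroxy ketone
Product: 25 target CNP0265715.1
Conditions: Me4NBH(OAc)3, MeCN/AcOH (4:1), −30 °C
Reagents that add atoms: none
Why: Evans–Saksena reduction, in which the C4 hydroxyl exchanges onto boron and delivers hydride intramolecularly to the concave face of the C2 ketone, which should give the C2 alcohol anti to the C4 hydroxyl without touching the esters or the epoxide.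

Compound list
1 | methyl 4-methyl-3-oxopentanoate | CC(C)C(=O)CC(=O)OC | starting material
2 | methyl (3S)-3-hydroxy-4-methylpentanoate | CC(C)[C@@H](O)CC(=O)OC | intermediate
3 | tert-butyl bromoacetate | CC(C)(C)OC(=O)CBr | starting material
4 | methyl (2R,3R)-2-(2-tert-butoxy-2-oxoethyl)-3-hydroxy-4-methylpentanoate | CC(C)[C@@H](O)[C@@H](CC(=O)OC(C)(C)C)C(=O)OC | intermediate
5 | tert-butyl (3R)-3-[(1R)-1-hydroxy-2-methylpropyl]-4-[methoxy(methyl)amino]-4-oxobutanoate | CC(C)[C@@H](O)[C@@H](CC(=O)OC(C)(C)C)C(=O)N(C)OC | intermediate
6 | 2-methylallylmagnesium chloride | CC(=C)C[Mg]Cl | starting material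
7 | tert-butyl (3R)-3-[(1R)-1-hydroxy-2-methylpropyl]-6-methyl-4-oxohept-6-enoate | CC(C)[C@@H](O)[C@@H](CC(=O)OC(C)(C)C)C(=O)CC(C)=C | intermediate
8 | tert-butyl (3S,4S)-4-hydroxy-3-[(1R)-1-hydroxy-2-methylpropyl]-6-methylhept-6-enoate | CC(C)[C@@H](O)[C@@H](CC(=O)OC(C)(C)C)[C@@H](O)CC(C)=C | intermediate
9 | (4R,5S)-4-[(1R)-1-hydroxy-2-methylpropyl]-5-(2-methylprop-2-en-1-yl)oxolan-2-one | CC(C)[C@@H](O)[C@H]1CC(=O)O[C@H]1CC(C)=C | intermediate
10 | (4S,5S)-5-(2-methylprop-2-en-1-yl)-4-[(1R)-2-methyl-1-(triethylsilyloxy)propyl]oxolan-2-one | CC(C)[C@@H](O[Si](CC)(CC)CC)[C@H]1CC(=O)O[C@H]1CC(C)=C | intermediate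
11 | (3S,4S,5S)-3-methyl-5-(2-methylprop-2-en-1-yl)-4-[(1R)-2-methyl-1-(triethylsilyloxy)propyl]oxolan-2-one | CC(C)[C@@H](O[Si](CC)(CC)CC)[C@H]1[C@H](C)C(=O)O[C@H]1CC(C)=C | intermediate
12 | acrolein (prop-2-enal) | C=CC=O | starting material
13 | (3R,4S,5S)-3-(1-hydroxyprop-2-en-1-yl)-3-methyl-5-(2-methylprop-2-en-1-yl)-4-[(1R)-2-methyl-1-(triethylsilyloxy)propyl]oxolan-2-one, both epimers at the carbinol carbon | CC(C)[C@@H](O[Si](CC)(CC)CC)[C@H]1[C@](C)(C(O)C=C)C(=O)O[C@H]1CC(C)=C | intermediate
14 | (3R,4S,5S)-3-methyl-5-(2-methylprop-2-en-1-yl)-4-[(1R)-2-methyl-1-(triethylsilyloxy)propyl]-3-(prop-2-enoyl)oxolan-2-one | CC(C)[C@@H](O[Si](CC)(CC)CC)[C@H]1[C@](C)(C(=O)C=C)C(=O)O[C@H]1CC(C)=C | intermediate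
15 | (3R,4S,5S)-3-[(1S)-1-hydroxyprop-2-en-1-yl]-3-methyl-5-(2-methylprop-2-en-1-yl)-4-[(1R)-2-methyl-1-(triethylsilyloxy)propyl]oxolan-2-one | CC(C)[C@@H](O[Si](CC)(CC)CC)[C@H]1[C@](C)([C@@H](O)C=C)C(=O)O[C@H]1CC(C)=C | intermediate
16 | (3R,4S,5S)-5-hydroxy-3-[(1S)-1-hydroxyprop-2-en-1-yl]-3,7-dimethyl-4-[(1R)-2-methyl-1-(triethylsilyloxy)propyl]oct-7-en-2-one, in equilibrium with its five-membered hemiketal | CC(C)[C@@H](O[Si](CC)(CC)CC)[C@H]([C@@H](O)CC(C)=C)[C@@](C)(C(C)=O)[C@@H](O)C=C | intermediate
17 | 1-[(1R,2S,6S,7S)-2,6-dihydroxy-1,4-dimethyl-7-[(1R)-2-methyl-1-(triethylsilyloxy)propyl]cyclohept-3-en-1-yl]ethan-1-one | O[C@H]1CC(C)=C[C@H](O)[C@@](C(C)=O)(C)[C@@H]1[C@H](O[Si](CC)(CC)CC)C(C)C | intermediate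
18 | epoxy diol: 17 with the C8–C9 alkene turned into the epoxide on the face of the C10 hydroxyl; (1R,4R,5S,6S,8S,9R,10R) | O[C@H]1C[C@]2(C)O[C@@H]2[C@H](O)[C@@](C(C)=O)(C)[C@@H]1[C@H](O[Si](CC)(CC)CC)C(C)C | intermediate
19 | tigloyl chloride, (2E)-2-methylbut-2-enoyl chloride | C/C=C(\C)C(Cl)=O | starting material
20 | bis-tiglate methyl ketone: 18 with both hydroxyls (C6, C10) esterified by (2E)-2-methylbut-2-enoic acid; (1R,4R,5S,6S,8S,9R,10R) | C/C=C(\C)C(=O)O[C@H]1C[C@]2(C)O[C@@H]2[C@H](OC(=O)/C(C)=C/C)[C@@](C(C)=O)(C)[C@@H]1[C@H](O[Si](CC)(CC)CC)C(C)C | intermediate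
21 | trifluoroacetyl diketone: 20 with the acetyl group extended to a 4,4,4-trifluoro-3-oxobutanoyl group | C/C=C(\C)C(=O)O[C@H]1C[C@]2(C)O[C@@H]2[C@H](OC(=O)/C(C)=C/C)[C@@](C(=O)CC(=O)C(F)(F)F)(C)[C@@H]1[C@H](O[Si](CC)(CC)CC)C(C)C | intermediate
22 | diazoketone: cycloheptane with diazoacetyl and methyl on C1, (1R)-2-methyl-1-(triethylsilyloxy)propyl on C5, tiglates on C6 and C10, C8–C9 epoxide with methyl on C8; (1R,4R,5S,6S,8S,9R,10R) | C/C=C(\C)C(=O)O[C@H]1C[C@]2(C)O[C@@H]2[C@H](OC(=O)/C(C)=C/C)[C@@](C(=O)C=[N+]=[N-])(C)[C@@H]1[C@H](O[Si](CC)(CC)CC)C(C)C | intermediate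
23 | cis-fused cyclopentanone: C2 ketone, C4 bearing isopropyl and triethylsilyloxy, tiglates on C6 and C10, C8–C9 epoxide; (1R,4R,5S,6S,8S,9R,10R) | C/C=C(\C)C(=O)O[C@H]1C[C@]2(C)O[C@@H]2[C@H](OC(=O)/C(C)=C/C)[C@@]2(C)[C@@H]1[C@](O[Si](CC)(CC)CC)(C(C)C)CC2=O | intermediate
24 | β-hydroxy ketone: 23 with the free tertiary C4 hydroxyl; (1R,4R,5S,6S,8S,9R,10R) | C/C=C(\C)C(=O)O[C@H]1C[C@]2(C)O[C@@H]2[C@H](OC(=O)/C(C)=C/C)[C@@]2(C)[C@@H]1[C@](O)(C(C)C)CC2=O | intermediate
25 | CNP0265715.1: (1S,2S,4R,5S,6S,8S,9R,10R)-8,9-epoxy-2,4-dihydroxy-4-isopropyl-1,8-dimethyl hydroazulene 6,10-ditiglate | C/C=C(\C)C(=O)O[C@H]1C[C@]2(C)O[C@@H]2[C@H](OC(=O)/C(C)=C/C)[C@@]2(C)[C@@H]1[C@](O)(C(C)C)C[C@@H]2O | target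

Total step count: 19. Longest linear sequence: 19 steps (from 1).

Steps most likely to fail

Step 17. The carbenoid may insert at C6–H instead of C4–H, be captured by the epoxide or an ester oxygen as an ylide, add to a tiglate alkene, or dimerise. The fallback forms the same C3–C4 bond by carbonyl chemistry and sets out from 20. Buffered HF·pyridine removes the silyl group to give the C4 alcohol F1. Dess–Martin periodinane oxidises it to the 1,4-diketone F2. Catalytic KOt-Bu in THF at −20 °C then brings about the intramolecular aldol addition of the methyl ketone enolate (C3) to the isopropyl ketone (C4), the reaction by which 1,4-diketones give 3-hydroxycyclopentanones. The isopropyl group should take the convex face of the cis-fused bicycle, which gives 24, where the route is rejoined. Epimerisation at C5 and dehydration to the cyclopentenone are the processes to watch.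

Step 6. The ring may close through the C4 oxygen instead of the C6 oxygen, or the two lactones may form as a mixture. The fallback blocks the C4 oxygen before the C6 oxygen exists and sets out from 7. TESCl and imidazole in DMF give the silyl ether ketone F3. LiBH(s-Bu)3 in THF at −78 °C reduces it under Felkin–Anh control, hydride arriving anti to the large C4 substituent on C5 and reinforced by the anti β-silyloxy group. This gives the hydroxy ester F4 as its lithium alkoxide, which has only one free oxygen and closes onto the tert-butyl ester on warming to room temperature; with lithium as counter-ion a 1,3-silyl shift should be slow. The product is 10.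

Step 11. Hydride may arrive on the wrong face of the ketone, or the vinyl ketone may be reduced in the conjugate sense. The fallback replaces the vinyl ketone by an ynone, a substrate class for which catalyst-controlled transfer hydrogenation is dependable, and sets out from 11. LiN(i-Pr)2 and 3-(trimethylsilyl)prop-2-ynal give the alkynyl carbinols F5. Dess–Martin periodinane gives the ynone F6. Noyori transfer hydrogenation with RuCl[(R,R)-TsDPEN](p-cymene) in i-PrOH gives the propargylic alcohol F7; the (R,R) complex is chosen on the assumption that the alkyne takes the place of the unsaturated group. K2CO3 in MeOH removes the alkyne silyl group to give F8. Semi-hydrogenation with H2 over Pd/CaCO3 poisoned with Pb(OAc)2 (Lindlar catalyst) and quinoline returns 15.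

Further compounds
F1 | step 17 | C4 alcohol: 20 without the triethylsilyl group | C/C=C(\C)C(=O)O[C@H]1C[C@]2(C)O[C@@H]2[C@H](OC(=O)/C(C)=C/C)[C@@](C(C)=O)(C)[C@@H]1[C@H](O)C(C)C
F2 | step 17 | 1,4-diketone: acetyl on C1 and 2-methylpropanoyl on C5 | C/C=C(\C)C(=O)O[C@H]1C[C@]2(C)O[C@@H]2[C@H](OC(=O)/C(C)=C/C)[C@@](C(C)=O)(C)[C@@H]1C(=O)C(C)C
F3 | step 6 | tert-butyl (3R)-6-methyl-3-[(1R)-2-methyl-1-(triethylsilyloxy)propyl]-4-oxohept-6-enoate | CC(C)[C@@H](O[Si](CC)(CC)CC)[C@@H](CC(=O)OC(C)(C)C)C(=O)CC(C)=C
F4 | step 6 | tert-butyl (3S,4S)-4-hydroxy-6-methyl-3-[(1R)-2-methyl-1-(triethylsilyloxy)propyl]hept-6-enoate | CC(C)[C@@H](O[Si](CC)(CC)CC)[C@@H](CC(=O)OC(C)(C)C)[C@@H](O)CC(C)=C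
F5 | step 11 | 3-[1-hydroxy-3-(trimethylsilyl)prop-2-yn-1-yl] analogue of 13, both carbinol epimers | CC(C)[C@@H](O[Si](CC)(CC)CC)[C@H]1[C@](C)(C(O)C#C[Si](C)(C)C)C(=O)O[C@H]1CC(C)=C
F6 | step 11 | ynone: 3-[3-(trimethylsilyl)prop-2-ynoyl] analogue of 14 | CC(C)[C@@H](O[Si](CC)(CC)CC)[C@H]1[C@](C)(C(=O)C#C[Si](C)(C)C)C(=O)O[C@H]1CC(C)=C
F7 | step 11 | silylated propargylic alcohol with the carbinol configuration of 15 | CC(C)[C@@H](O[Si](CC)(CC)CC)[C@H]1[C@](C)([C@@H](O)C#C[Si](C)(C)C)C(=O)O[C@H]1CC(C)=C
F8 | step 11 | terminal propargylic alcohol with the carbinol configuration of 15 | CC(C)[C@@H](O[Si](CC)(CC)CC)[C@H]1[C@](C)([C@@H](O)C#C)C(=O)O[C@H]1CC(C)=C
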